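Ring B with C5 and C10 is taken from (1R,5R)-(+)-verbenone: copper-catalysed addition anti to the gem-dimethyl bridge builds C10, and cleavage of the cyclobutane C–C bond turns the bridge carbon into an isopropenyl group, the future C4, C18 and C19. Everything rests on closing ring A last, at C3–C4: the tertiary nitrile-stabilised carbanion at C4 of a 3,4-seco-labdane displaces a C3 iodide. In one operation this forms ring A and the C4 quaternary stereocentre; it exploits the 1,3-diaxial relation between C4 and the C20 methyl on C10, which only the rod-like nitrile (C19 acid surrogate) tolerates in the axial site. Carboalumination, etherification with silylated cryptomeridiol and nitrile-to-acid conversion finish.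

Key step: step 10

Remark: labdane numbering (C1–C20) and primed eudesmane numbering (C1′–C15′) are used for all intermediates; α/β refer to the usual ring B orientation (H-5 α, CH3-20 β), also in the pinane-bridged and ring-A-open compounds. (+)-β-Eudesmol and (1R,5R)-(+)-verbenone are taken as commercial natural-product starting materials.

Step 1
Reactants: 1 (1R,5R)-(+)-verbenone; 2 (3-bromopropoxy)(tert-butyl)dimethylsilane
Product: 3 pinane trimethylsilyl enol ether
Conditions: 2, Mg, THF (Grignard reagent); then CuBr·SMe2 (10 mol %), TMSCl, HMPA, 1, THF, −78 → −40 °C; Et3N work-up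
Reagents that add atoms: chlorotrimethylsilane C[Si](C)(C)Cl
Why: Copper-catalysed 1,4-addition of the Grignard reagent to the β,β-disubstituted enone should occur on the face anti to the gem-dimethyl bridge, which sets C10 (methyl syn to the bridge, chain anti), and silylation of the enolate in the flask stores its C8=C9 regiochemistry.

Step 2
Reactants: 3 pinane trimethylsilyl enol ether; 4 methyl vinyl ketone
Product: 6 pinane diketone, via enol silane 5 (not isolated)
Conditions: Sc(OTf)3 (5 mol %), CH2Cl2, −78 °C; then 1 M aq. HCl, 0 °C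
Reagents that add atoms: none
Why: Lewis-acid-catalysed Mukaiyama–Michael addition of the regiodefined silyl enol ether forms C9–C11 without a free enolate and passes the silyl group to the acceptor enolate, which the acidic work-up hydrolyses; the electrophile enters anti to the bridge (this C9 configuration is inverted in step 3).

Step 3
Reactants: 6 pinane diketone
Product: 8 pinane keto alkyne, via enol phosphate 7 (not isolated)
Conditions: LiN(iPr)2 (1.1 equiv), THF, −78 °C; ClP(O)(OEt)2; then LiN(iPr)2 (3.3 equiv), −78 → 0 °C; AcOH, THF, −78 °C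
Reagents that add atoms: none
Why: One-pot methyl ketone to terminal alkyne conversion (kinetic terminal enolate, enol phosphate, base-induced elimination), in which the excess amide also forms the only possible ring enolate (C8=C9, the bridgehead C7 cannot enolise) and kinetic protonation from the face anti to the gem-dimethyl bridge should place H-9 α and the but-3-ynyl chain β (syn to the bridge).

Step 4
Reactants: 8 pinane keto alkyne
Product: 9 ring B enol acetate
Conditions: BF3·OEt2, Zn(OAc)2, Ac2O, 0 °C → rt
Reagents that add atoms: acetic anhydride CC(=O)OC(C)=O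
Why: Acetylative Lewis-acid fragmentation of the cyclobutyl ketone (retro-Prins type): activation of the C8 carbonyl breaks the strained C7–C4 bond, the enol is trapped as the C7=C8 acetate, the tertiary C4 cation loses a methyl proton to give the isopropenyl group on C5 and the primary silyl ether is exchanged for acetate, while C5, C9 and C10 are untouched.

Step 5
Reactants: 9 ring B enol acetate
Product: 11 primary alcohol, via alkylborane 10 (not isolated)
Conditions: 9-BBN, THF, 0 °C → rt; then 30% H2O2, aq. NaOAc, 0 °C
Reagents that add atoms: hydrogen peroxide OO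
Why: Anti-Markovnikov hydroboration–oxidation, relying on the known preference of 9-BBN for a 1,1-disubstituted alkene over a terminal alkyne and on its inertness toward the enol acetate; the C4 epimer mixture at the new C19 alcohol is of no consequence because C4 becomes planar in step 10.

Step 6
Reactants: 11 primary alcohol
Product: 13 seco nitrile, via seco aldehyde 12 (not isolated)
Conditions: TEMPO (10 mol %), PhI(OAc)2, NH4OAc, MeCN–H2O, rt
Reagents that add atoms: ammonium acetate CC(=O)[O-].[NH4+]
Why: Oxoammonium-mediated oxidation to the aldehyde, imine formation with ammonia and a second oxidation give the C19 nitrile in one pot (oxidative alcohol-to-nitrile conversion), leaving acetates, alkyne and enol ester intact.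

Step 7
Reactants: 13 seco nitrile
Product: 14 keto alcohol nitrile
Conditions: K2CO3, MeOH, 0 °C → rt
Reagents that add atoms: none
Why: Base-catalysed transesterification removes both acetyl groups, the enol acetate collapsing to the C8 ketone by protonation at C7; the hindered tertiary H-9 is removed only slowly under these mild conditions and the 9β chain is also the equatorial arrangement, so C9 should stay intact.

Step 8
Reactants: 14 keto alcohol nitrile
Product: 15 methylene alcohol nitrile
Conditions: Ph3PCH3Br, KOtBu, THF, 0 → 50 °C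
Reagents that add atoms: methyltriphenylphosphonium bromide C[P+](c1ccccc1)(c1ccccc1)c1ccccc1.[Br-]
Why: Wittig methylenation installs C17 while C3 still carries only a hydroxyl, so that no enolate alkylation can compete; no stereocentre is formed, and C9 can no longer epimerise once the carbonyl is gone.

Step 9
Reactants: 15 methylene alcohol nitrile
Product: 16 seco iodide
Conditions: I2, PPh3, imidazole, CH2Cl2, 0 °C
Reagents that add atoms: iodine II
Why: Appel-type iodination converts the primary C3 alcohol into the primary iodide under neutral conditions that tolerate nitrile, alkyne and alkene.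

Step 10
Reactants: 16 seco iodide
Product: 17 bicyclic nitrile
Conditions: LiN(iPr)2 (2.3 equiv), THF–DMPU, −78 → 0 °C; then H2O
Reagents that add atoms: none
Why: LiN(iPr)2 removes the alkyne proton (the acetylide is a spectator) and the C4–H of both C4 epimers, which converge on one planar N-lithiated keteniminate; this tertiary carbanion displaces iodide at C3 by intramolecular SN2 alkylation, the closest known reaction type being the alkylative cyclisation of metalated nitriles to cyclohexanes with quaternary centres. Ring A closes in the 6-exo-tet mode through a chair transition state that is trans-fused to ring B, because H-5 α and CH3-20 β are already in place on the ring B chair. The only new stereocentre, C4, is under substrate control: the carbanion substituent that turns axial becomes 1,3-diaxial to the C20 methyl on C10, and the rod-like C≡N (very small A value) should take this site and leave CH3-18 equatorial, so that C19 emerges β as in the target. The nitrile is chosen over an ester because the linear keteniminate has no allylic 1,3-strain with the substituents on C5 and its small cylindrical C≡N tolerates the axial site. The step needs C- over N-alkylation, substitution over E2 and intra- over intermolecular reaction, which the soft primary iodide, the low temperature, the six-membered ring size and moderate dilution should secure.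

Step 11
Reactants: 17 bicyclic nitrile
Product: 19 allylic alcohol, via alkenylalane 18 (not isolated)
Conditions: Me3Al, Cp2ZrCl2 (0.3 equiv), CH2Cl2, 0 °C → rt; volatiles removed; n-BuLi, THF–hexane, −78 °C; (CH2O)n, → rt
Reagents that add atoms: trimethylaluminium C[Al](C)C; formaldehyde (from paraformaldehyde) C=O
Why: Zirconium-catalysed syn-carboalumination of the terminal alkyne (Negishi carboalumination) places methyl at C13 and aluminium at C14, which sets the 13E geometry, and the alanate formed with n-BuLi is hydroxymethylated by formaldehyde with retention to add C15.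

Step 12
Reactants: 19 allylic alcohol
Product: 20 allylic bromide
Conditions: CBr4, PPh3, CH2Cl2, −20 °C
Reagents that add atoms: carbon tetrabromide BrC(Br)(Br)Br
Why: Appel bromination of the primary allylic alcohol should proceed by SN2 without allylic transposition or loss of the E geometry.

Step 13
Reactants: 21 (+)-β-eudesmol
Product: 22 β-eudesmol triethylsilyl ether
Conditions: TESOTf, 2,6-lutidine, CH2Cl2, 0 °C
Reagents that add atoms: triethylsilyl trifluoromethanesulfonate CC[Si](CC)(CC)OS(=O)(=O)C(F)(F)F
Why: Silylation of the only (tertiary) hydroxyl with the reactive silyl triflate masks O-11′, so that the C4′ hydroxyl made later is the single free alcohol.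

Step 14
Reactants: 22 β-eudesmol triethylsilyl ether
Product: 23 eudesmane spiro-epoxide
Conditions: mCPBA, NaHCO3, CH2Cl2, 0 °C
Reagents that add atoms: 3-chloroperoxybenzoic acid OOC(=O)c1cccc(Cl)c1
Why: Prilezhaev epoxidation of the exocyclic C4′=C15′ alkene should occur from the α face because the β face is shielded by the axial C10′ methyl, which sets the C4′–O bond α (equatorial).

Step 15
Reactants: 23 eudesmane spiro-epoxide
Product: 24 silylated cryptomeridiol
Conditions: LiEt3BH, THF, 0 °C → rt; then H2O
Reagents that add atoms: none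
Why: SN2 hydride opening of the spiro-epoxide at the primary C15′ gives the tertiary 4′α-alcohol with the 4′β-methyl without touching the stereocentre.

Step 16
Reactants: 20 allylic bromide; 24 silylated cryptomeridiol
Product: 25 coupled ether nitrile
Conditions: 24, KH, 18-crown-6, THF, 0 °C; then 20, Bu4NI (cat.), 0 °C → rt
Reagents that add atoms: none
Why: Williamson ether synthesis in which the crown-ether-activated potassium alkoxide of the tertiary alcohol displaces the primary allylic bromide by SN2, so that the C4′ configuration and the 13E alkene are both preserved.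

Step 17
Reactants: 25 coupled ether nitrile
Product: 27 neopentyl aldehyde, via aluminated aldimine 26 (not isolated)
Conditions: iBu2AlH, toluene, −78 °C → rt; then 10% aq. citric acid, 0 °C
Reagents that add atoms: water O
Why: Partial reduction of the hindered axial nitrile by a single hydride transfer gives an aluminated aldimine that is hydrolysed on mildly acidic work-up to the C19 aldehyde, no other reducible group being present.

Step 18
Reactants: 27 neopentyl aldehyde
Product: 28 silyl-protected acid
Conditions: NaClO2, NaH2PO4, 2-methyl-2-butene, tBuOH–H2O, rt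
Reagents that add atoms: sodium chlorite [Na+].[O-]Cl=O
Why: Pinnick oxidation converts the hindered aldehyde into the carboxylic acid while 2-methyl-2-butene scavenges hypochlorous acid and so spares both alkenes.

Step 19
Reactants: 28 silyl-protected acid
Product: 29 target acid
Conditions: HF·pyridine, pyridine, THF, 0 °C → rt
Reagents that add atoms: none
Why: Fluoride-mediated cleavage of the tertiary triethylsilyl ether liberates the C11′ alcohol under buffered conditions that should neither ionise the allylic ether nor isomerise the exocyclic alkene.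

Compound list

1 | (1R,5R)-(+)-verbenone, (1R,5R)-4,6,6-trimethylbicyclo[3.1.1]hept-3-en-2-one | O=C1C=C(C)[C@H]2C[C@@H]1C2(C)C | starting material
2 | (3-bromopropoxy)(tert-butyl)dimethylsilane | BrCCCO[Si](C)(C)C(C)(C)C | starting material
3 | 2-(trimethylsilyloxy)-4,6,6-trimethyl-4-[3-(tert-butyldimethylsilyloxy)propyl]bicyclo[3.1.1]hept-2-ene, silyloxypropyl chain anti and 4-methyl syn to the gem-dimethyl bridge | C[Si](C)(C)OC1=C[C@@](C)(CCCO[Si](C)(C)C(C)(C)C)[C@H]2C[C@@H]1C2(C)C | intermediate
4 | methyl vinyl ketone (but-3-en-2-one) | C=CC(C)=O | starting material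
5 | trimethylsilyl enol ether of the Michael adduct, 3-[3-(trimethylsilyloxy)but-2-enyl] pinane ketone (not isolated) | O=C1[C@@H](CC=C(C)O[Si](C)(C)C)[C@@](C)(CCCO[Si](C)(C)C(C)(C)C)[C@H]2C[C@@H]1C2(C)C | intermediate
6 | 4,6,6-trimethyl-3-(3-oxobutyl)-4-[3-(tert-butyldimethylsilyloxy)propyl]bicyclo[3.1.1]heptan-2-one, 3-oxobutyl chain anti to the bridge (C11 α) | O=C1[C@@H](CCC(C)=O)[C@@](C)(CCCO[Si](C)(C)C(C)(C)C)[C@H]2C[C@@H]1C2(C)C | intermediate
7 | enol phosphate of 6, diethyl 4-(pinan-2-on-3-yl)but-1-en-2-yl phosphate (not isolated) | O=C1[C@@H](CCC(=C)OP(=O)(OCC)OCC)[C@@](C)(CCCO[Si](C)(C)C(C)(C)C)[C@H]2C[C@@H]1C2(C)C | intermediate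
8 | 3-(but-3-yn-1-yl)-4,6,6-trimethyl-4-[3-(tert-butyldimethylsilyloxy)propyl]bicyclo[3.1.1]heptan-2-one, butynyl chain syn to the bridge (H-9 α, C11 β) | O=C1[C@H](CCC#C)[C@@](C)(CCCO[Si](C)(C)C(C)(C)C)[C@H]2C[C@@H]1C2(C)C | intermediate
9 | 5-(3-acetoxypropyl)-6-(but-3-yn-1-yl)-5-methyl-4-(prop-1-en-2-yl)cyclohex-1-en-1-yl acetate (H-5 α, CH3-20 β, H-9 α) | CC(=O)OC1=CC[C@@H](C(C)=C)[C@](C)(CCCOC(C)=O)[C@H]1CCC#C | intermediate
10 | B-alkyl-9-borabicyclo[3.3.1]nonane adduct of 9 at C19 (C4 epimers; not isolated) | CC(=O)OC1=CC[C@@H](C(C)CB2C3CCCC2CCC3)[C@](C)(CCCOC(C)=O)[C@H]1CCC#C | intermediate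
11 | 5-(3-acetoxypropyl)-6-(but-3-yn-1-yl)-4-(1-hydroxypropan-2-yl)-5-methylcyclohex-1-en-1-yl acetate (C4 epimers) | CC(=O)OC1=CC[C@@H](C(C)CO)[C@](C)(CCCOC(C)=O)[C@H]1CCC#C | intermediate
12 | C19 aldehyde, 4-(1-oxopropan-2-yl) analogue of 11 (C4 epimers; not isolated) | CC(=O)OC1=CC[C@@H](C(C)C=O)[C@](C)(CCCOC(C)=O)[C@H]1CCC#C | intermediate
13 | 5-(3-acetoxypropyl)-6-(but-3-yn-1-yl)-4-(1-cyanoethyl)-5-methylcyclohex-1-en-1-yl acetate (C4 epimers) | CC(=O)OC1=CC[C@@H](C(C)C#N)[C@](C)(CCCOC(C)=O)[C@H]1CCC#C | intermediate
14 | 2-[3-(but-3-yn-1-yl)-2-(3-hydroxypropyl)-2-methyl-4-oxocyclohexyl]propanenitrile (H-5 α, CH3-20 β, H-9 α; C4 epimers) | O=C1CC[C@@H](C(C)C#N)[C@](C)(CCCO)[C@H]1CCC#C | intermediate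
15 | 2-[3-(but-3-yn-1-yl)-2-(3-hydroxypropyl)-2-methyl-4-methylidenecyclohexyl]propanenitrile (C4 epimers) | C=C1CC[C@@H](C(C)C#N)[C@](C)(CCCO)[C@H]1CCC#C | intermediate
16 | 2-[3-(but-3-yn-1-yl)-2-(3-iodopropyl)-2-methyl-4-methylidenecyclohexyl]propanenitrile (C4 epimers) | C=C1CC[C@@H](C(C)C#N)[C@](C)(CCCI)[C@H]1CCC#C | intermediate
17 | (1S,4aR,5S,8aR)-5-(but-3-yn-1-yl)-1,4a-dimethyl-6-methylidenedecahydronaphthalene-1-carbonitrile | C=C1CC[C@@H]2[C@](C)(CCC[C@]2(C)C#N)[C@H]1CCC#C | intermediate
18 | (E)-alkenyl(dimethyl)alane from 17, aluminium on C14 (not isolated) | C=C1CC[C@@H]2[C@](C)(CCC[C@]2(C)C#N)[C@H]1CC/C(C)=C/[Al](C)C | intermediate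
19 | (1S,4aR,5S,8aR)-5-[(3E)-5-hydroxy-3-methylpent-3-en-1-yl]-1,4a-dimethyl-6-methylidenedecahydronaphthalene-1-carbonitrile | C=C1CC[C@@H]2[C@](C)(CCC[C@]2(C)C#N)[C@H]1CC/C(C)=C/CO | intermediate
20 | (1S,4aR,5S,8aR)-5-[(3E)-5-bromo-3-methylpent-3-en-1-yl]-1,4a-dimethyl-6-methylidenedecahydronaphthalene-1-carbonitrile | C=C1CC[C@@H]2[C@](C)(CCC[C@]2(C)C#N)[C@H]1CC/C(C)=C/CBr | intermediate
21 | (+)-β-eudesmol, 2-[(2R,4aR,8aS)-4a-methyl-8-methylidenedecahydronaphthalen-2-yl]propan-2-ol | C=C1CCC[C@]2(C)CC[C@@H](C(C)(C)O)C[C@H]21 | starting material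
22 | β-eudesmol triethylsilyl ether | C=C1CCC[C@]2(C)CC[C@@H](C(C)(C)O[Si](CC)(CC)CC)C[C@H]21 | intermediate
23 | 4′α,15′-epoxide of 22 (oxygen α, CH2 β) | C1O[C@@]12CCC[C@]3(C)CC[C@@H](C(C)(C)O[Si](CC)(CC)CC)C[C@H]32 | intermediate
24 | (1R,4aR,7R,8aR)-1,4a-dimethyl-7-[2-(triethylsilyloxy)propan-2-yl]decahydronaphthalen-1-ol (11′-O-triethylsilyl cryptomeridiol) | O[C@]1(C)CCC[C@]2(C)CC[C@@H](C(C)(C)O[Si](CC)(CC)CC)C[C@H]21 | intermediate
25 | (1S,4aR,5S,8aR)-5-[(3E)-5-{[(1R,4aR,7R,8aR)-1,4a-dimethyl-7-(2-triethylsilyloxypropan-2-yl)decahydronaphthalen-1-yl]oxy}-3-methylpent-3-en-1-yl]-1,4a-dimethyl-6-methylidenedecahydronaphthalene-1-carbonitrile | C=C1CC[C@@H]2[C@](C)(CCC[C@]2(C)C#N)[C@H]1CC/C(C)=C/CO[C@]1(C)CCC[C@]2(C)CC[C@@H](C(C)(C)O[Si](CC)(CC)CC)C[C@H]21 | intermediate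
26 | N-(diisobutylalumino) aldimine of 25 at C19 (not isolated) | C=C1CC[C@@H]2[C@](C)(CCC[C@]2(C)C=N[Al](CC(C)C)CC(C)C)[C@H]1CC/C(C)=C/CO[C@]1(C)CCC[C@]2(C)CC[C@@H](C(C)(C)O[Si](CC)(CC)CC)C[C@H]21 | intermediate
27 | C19 aldehyde, 1-carbaldehyde analogue of 25 | C=C1CC[C@@H]2[C@](C)(CCC[C@]2(C)C=O)[C@H]1CC/C(C)=C/CO[C@]1(C)CCC[C@]2(C)CC[C@@H](C(C)(C)O[Si](CC)(CC)CC)C[C@H]21 | intermediate
28 | 11′-O-triethylsilyl ether of the target acid | C=C1CC[C@@H]2[C@](C)(CCC[C@]2(C)C(=O)O)[C@H]1CC/C(C)=C/CO[C@]1(C)CCC[C@]2(C)CC[C@@H](C(C)(C)O[Si](CC)(CC)CC)C[C@H]21 | intermediate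
29 | (1S,4aR,5S,8aR)-5-[(3E)-5-{[(1R,4aR,7R,8aR)-7-(2-hydroxypropan-2-yl)-1,4a-dimethyldecahydronaphthalen-1-yl]oxy}-3-methylpent-3-en-1-yl]-1,4a-dimethyl-6-methylidenedecahydronaphthalene-1-carboxylic acid | C=C1CC[C@@H]2[C@](C)(CCC[C@]2(C)C(=O)O)[C@H]1CC/C(C)=C/CO[C@]1(C)CCC[C@]2(C)CC[C@@H](C(C)(C)O)C[C@H]21 | target

Step count. Total: 19 steps. Longest linear sequence: 16 steps (steps 1–12 and 16–19); the eudesmane alcohol 24 takes 3 steps (13–15).

Steps most likely to fail. The ring closure of step 10 belongs to a well-precedented reaction class (alkylative cyclisation of metalated nitriles) and is judged less exposed than the three steps below.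

Step 16. The hindered, strongly basic tertiary alkoxide may act as a base, so that 1,4-elimination of HBr from the allylic bromide outruns the SN2 etherification. The fallback sets out from 24 and 17 and comes back at 25; it makes the C15–O bond first and the C14–C15 bond last. Alcohol 24 would be converted with DMSO, Ac2O and AcOH into the methylthiomethyl ether F1, and this with SO2Cl2 in CH2Cl2 at −78 °C into the chloromethyl ether F2. Alkyne 17 would be carboaluminated as in step 11, and the alkenylalane 18, activated with n-BuLi, would be alkylated by the chloromethyl ether F2 to give 25 directly.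

Step 3. Three events share one flask, and each can go astray: enolisation of the methyl ketone at the internal instead of the terminal position, premature enolisation of the ring ketone, and incomplete kinetic protonation at C9. The fallback sets out from 3 and comes back at 8; it replaces the Michael addition and ketone-to-alkyne conversion by alkylation and aldehyde homologation. Treatment of 3 with MeLi and then allyl iodide would give the allyl ketone F3. Hydroboration with 9-BBN and oxidation would give the primary alcohol F4, and Dess–Martin periodinane the aldehyde F5. Seyferth–Gilbert homologation with the Ohira–Bestmann reagent (K2CO3, MeOH) would give the C9-epimeric alkyne F6. Enolisation with LiN(iPr)2 and kinetic protonation with AcOH at −78 °C would then invert C9 to give 8.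

Step 5. The isopropenyl group sits next to the C10 quaternary centre, so 9-BBN may add to the terminal alkyne at a comparable rate and double hydroboration of the alkyne would consume material. The fallback sets out from 9 and comes back at 14; it masks the alkyne as a silylalkyne before the hydroboration. Zinc-catalysed C-silylation of 9 (TMSOTf, Zn(OTf)2 cat., Et3N, CH2Cl2) would give the trimethylsilylalkyne F7. Hydroboration–oxidation as in step 5 would give the primary alcohol F8, and the oxidative nitrile formation of step 6 the nitrile F9. K2CO3 in MeOH would then remove both acetyl groups and the alkynyl silyl group in one operation to give 14.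

Further compounds

F1 | step 16 | 4′-O-(methylthiomethyl)-11′-O-triethylsilyl cryptomeridiol | CSCO[C@]1(C)CCC[C@]2(C)CC[C@@H](C(C)(C)O[Si](CC)(CC)CC)C[C@H]21
F2 | step 16 | 4′-O-(chloromethyl)-11′-O-triethylsilyl cryptomeridiol | ClCO[C@]1(C)CCC[C@]2(C)CC[C@@H](C(C)(C)O[Si](CC)(CC)CC)C[C@H]21
F3 | step 3 | 3-allyl-4,6,6-trimethyl-4-[3-(tert-butyldimethylsilyloxy)propyl]bicyclo[3.1.1]heptan-2-one, allyl anti to the bridge | O=C1[C@@H](CC=C)[C@@](C)(CCCO[Si](C)(C)C(C)(C)C)[C@H]2C[C@@H]1C2(C)C
F4 | step 3 | 3-(3-hydroxypropyl) analogue of F3 | O=C1[C@@H](CCCO)[C@@](C)(CCCO[Si](C)(C)C(C)(C)C)[C@H]2C[C@@H]1C2(C)C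
F5 | step 3 | 3-(3-oxopropyl) analogue of F3 (aldehyde) | O=C1[C@@H](CCC=O)[C@@](C)(CCCO[Si](C)(C)C(C)(C)C)[C@H]2C[C@@H]1C2(C)C
F6 | step 3 | C9 epimer of 8 (but-3-ynyl chain anti to the bridge) | O=C1[C@@H](CCC#C)[C@@](C)(CCCO[Si](C)(C)C(C)(C)C)[C@H]2C[C@@H]1C2(C)C
F7 | step 5 | 5-(3-acetoxypropyl)-5-methyl-4-(prop-1-en-2-yl)-6-[4-(trimethylsilyl)but-3-yn-1-yl]cyclohex-1-en-1-yl acetate | CC(=O)OC1=CC[C@@H](C(C)=C)[C@](C)(CCCOC(C)=O)[C@H]1CCC#C[Si](C)(C)C
F8 | step 5 | 4-(1-hydroxypropan-2-yl) analogue of F7 (C4 epimers) | CC(=O)OC1=CC[C@@H](C(C)CO)[C@](C)(CCCOC(C)=O)[C@H]1CCC#C[Si](C)(C)C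
F9 | step 5 | 4-(1-cyanoethyl) analogue of F7 (C4 epimers) | CC(=O)OC1=CC[C@@H](C(C)C#N)[C@](C)(CCCOC(C)=O)[C@H]1CCC#C[Si](C)(C)C
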